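**Strategy**

The butyrolactone (ring atoms O1, C2, C3, C4, C5) is opened at C2. This carbonyl carbon is the sole branch on a straight carbon backbone and sits on C3, which is allylic to the side-chain diene C1'=C2'(Me)–C3'=C4' and 1,3 to the oxygen on C5. Deleting C2 as carbon monoxide leaves a linear chain oxygenated at C3 and C5. The key step, a zerovalent-palladium carbonylative lactonisation, swaps the C3–O benzoate for the C3–C2 bond with inversion and joins C2 to O1, closing the only ring in one operation. Its precursor is the anti-3,5-diol 3-monobenzoate with free C5 hydroxyl, made by syn-aldol union of a west dienal with an east dienyl ethyl ketone and Evans–Tishchenko reduction.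

Key step: step 18

Assumption: Z-enol borinates carrying the isopinocampheyl groups from (+)-α-pinene are taken to attack the si face of aldehydes, as the allyl- and crotylboranes with the same ligands do; if the opposite sense held, the antipodal triflate would be used in step 16 with no other change.

**West fragment**

Step 1
Reactants: 1 prenyl acetate
Product: 2 (2E)-4-acetoxy-2-methylbut-2-enal
Conditions: SeO2 (1.1 equiv), 1,4-dioxane, 80 °C
Reagents that add atoms: selenium dioxide O=[Se]=O
Why: Allylic oxidation by SeO2 (ene reaction, then 2,3-sigmatropic shift) attacks the methyl group trans to the acetoxymethyl chain and should give the E-enal.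

Step 2
Reactants: 2 (2E)-4-acetoxy-2-methylbut-2-enal; 3 (triphenylphosphoranylidene)acetaldehyde
Product: 4 (2E,4E)-6-acetoxy-4-methylhexa-2,4-dienal
Conditions: 3 (1.1 equiv), toluene, 70 °C
Reagents that add atoms: none
Why: Wittig olefination with the stabilised formyl ylide should give the E-alkene, the ylide being kept near one equivalent so that the new dienal is not homologated a second time.

Step 3
Reactants: 4 (2E,4E)-6-acetoxy-4-methylhexa-2,4-dienal; 5 (R)-4-benzyl-3-propionyloxazolidin-2-one
Product: 7 (R)-4-benzyl-3-[(2R,3S,4E,6E)-8-acetoxy-3-hydroxy-2,6-dimethylocta-4,6-dienoyl]oxazolidin-2-one, via di-n-butylboron enolate 6 (not isolated)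
Conditions: n-Bu2BOTf, iPr2NEt, CH2Cl2, −78 to 0 °C; then 4, −78 to 0 °C; pH 7 buffer, MeOH, H2O2, 0 °C
Reagents that add atoms: none
Why: Evans syn aldol reaction, in which the Z-boron enolate 6 reacts through a chair transition state on the face away from the benzyl group and so should set the 2R methyl and 3S hydroxyl centres.

Step 4
Reactants: 7 (R)-4-benzyl-3-[(2R,3S,4E,6E)-8-acetoxy-3-hydroxy-2,6-dimethylocta-4,6-dienoyl]oxazolidin-2-one
Product: 8 (2R,3S,4E,6E)-8-acetoxy-3-hydroxy-N-methoxy-N,2,6-trimethylocta-4,6-dienamide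
Conditions: MeNH(OMe)·HCl, AlMe3, CH2Cl2, −20 to 0 °C
Reagents that add atoms: N,O-dimethylhydroxylamine hydrochloride CNOC.Cl
Why: Weinreb transamidation, in which the aluminium amide, anchored by the free β-hydroxyl as its aluminium alkoxide, should open the imide at the exocyclic carbonyl faster than it attacks the unactivated acetate.

Step 5
Reactants: 8 (2R,3S,4E,6E)-8-acetoxy-3-hydroxy-N-methoxy-N,2,6-trimethylocta-4,6-dienamide
Product: 9 (2R,3S,4E,6E)-8-acetoxy-3-(tert-butyldimethylsilyloxy)-N-methoxy-N,2,6-trimethylocta-4,6-dienamide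
Conditions: TBSOTf, 2,6-lutidine, CH2Cl2, −78 to 0 °C
Reagents that add atoms: tert-butyldimethylsilyl triflate CC(C)(C)[Si](C)(C)OS(=O)(=O)C(F)(F)F
Why: Silylation of the secondary hydroxyl with a silyl triflate and a hindered base should leave the acetate and the amide untouched.

Step 6
Reactants: 9 (2R,3S,4E,6E)-8-acetoxy-3-(tert-butyldimethylsilyloxy)-N-methoxy-N,2,6-trimethylocta-4,6-dienamide
Product: 10 (3R,4S,5E,7E)-4-(tert-butyldimethylsilyloxy)-9-hydroxy-3,7-dimethylnona-5,7-dien-2-one
Conditions: MeMgBr (5 equiv), THF, −20 to 0 °C; aq. NH4Cl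
Reagents that add atoms: methylmagnesium bromide C[Mg]Br
Why: Weinreb ketone synthesis, in which the chelated tetrahedral adduct holds the amide at the ketone stage until work-up while the excess Grignard reagent also cleaves the acetate to the free allylic alcohol.

Step 7
Reactants: 10 (3R,4S,5E,7E)-4-(tert-butyldimethylsilyloxy)-9-hydroxy-3,7-dimethylnona-5,7-dien-2-one
Product: 11 (2E,4E,6S,7R)-6-(tert-butyldimethylsilyloxy)-3,7-dimethyl-8-oxonona-2,4-dienal
Conditions: MnO2 (excess), CH2Cl2, rt
Reagents that add atoms: none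
Why: Allylic oxidation with MnO2 should convert only the primary dienylic alcohol into the E,E-dienal and leave the ketone and its α-stereocentre alone.

**East fragment**

Step 8
Reactants: 12 hexanoyl chloride; 13 (R)-4-benzyloxazolidin-2-one
Product: 15 (R)-4-benzyl-3-hexanoyloxazolidin-2-one, via N-lithio oxazolidinone 14 (not isolated)
Conditions: n-BuLi, THF, −78 °C; then 12, −78 to 0 °C
Reagents that add atoms: none
Why: N-Acylation of the lithiated oxazolidinone 14 by the acid chloride.

Step 9
Reactants: 15 (R)-4-benzyl-3-hexanoyloxazolidin-2-one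
Product: 17 (R)-4-benzyl-3-[(2S)-2-(hydroxymethyl)hexanoyl]oxazolidin-2-one, via titanium enolate 16 (not isolated)
Conditions: TiCl4, iPr2NEt, CH2Cl2, 0 °C; then 1,3,5-trioxane, TiCl4, 0 °C
Reagents that add atoms: 1,3,5-trioxane C1OCOCO1
Why: Evans titanium-enolate hydroxymethylation (an aldol reaction with formaldehyde released from trioxane by TiCl4), in which the chelated Z-enolate 16 is attacked on the face away from the benzyl group and so should set the 2S centre.

Step 10
Reactants: 17 (R)-4-benzyl-3-[(2S)-2-(hydroxymethyl)hexanoyl]oxazolidin-2-one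
Product: 18 (R)-4-benzyl-3-[(2S)-2-{[(tert-butyldimethylsilyl)oxy]methyl}hexanoyl]oxazolidin-2-one
Conditions: TBSCl, imidazole, CH2Cl2, rt
Reagents that add atoms: tert-butyldimethylsilyl chloride CC(C)(C)[Si](C)(C)Cl
Why: Standard silylation of the primary hydroxyl, done at once so that the β-hydroxy imide cannot undergo acyl transfer.

Step 11
Reactants: 18 (R)-4-benzyl-3-[(2S)-2-{[(tert-butyldimethylsilyl)oxy]methyl}hexanoyl]oxazolidin-2-one
Product: 19 (2R)-2-{[(tert-butyldimethylsilyl)oxy]methyl}hexan-1-ol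
Conditions: LiBH4, MeOH (1 equiv), THF, 0 °C
Reagents that add atoms: none
Why: Reductive cleavage of the imide by LiBH4 at the exocyclic carbonyl should give the primary alcohol and release the auxiliary without touching the stereocentre.

Step 12
Reactants: 19 (2R)-2-{[(tert-butyldimethylsilyl)oxy]methyl}hexan-1-ol
Product: 20 (2S)-2-{[(tert-butyldimethylsilyl)oxy]methyl}hexanal
Conditions: Dess–Martin periodinane, NaHCO3, CH2Cl2, 0 °C to rt; used at once
Reagents that add atoms: none
Why: Dess–Martin oxidation under buffered, non-basic conditions should give the α-branched aldehyde without epimerisation.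

Step 13
Reactants: 20 (2S)-2-{[(tert-butyldimethylsilyl)oxy]methyl}hexanal; 3 (triphenylphosphoranylidene)acetaldehyde
Product: 21 (2E,4R)-4-{[(tert-butyldimethylsilyl)oxy]methyl}oct-2-enal
Conditions: 3 (1.2 equiv), toluene, 80 °C
Reagents that add atoms: none
Why: Wittig olefination with the stabilised formyl ylide should give the E-enal under neutral conditions that leave the stereocentre alone.

Step 14
Reactants: 21 (2E,4R)-4-{[(tert-butyldimethylsilyl)oxy]methyl}oct-2-enal; 22 pentan-3-one
Product: 24 (6E,8R)-8-{[(tert-butyldimethylsilyl)oxy]methyl}-5-hydroxy-4-methyldodec-6-en-3-one, via lithium enolate 23 (not isolated)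
Conditions: LiN(iPr)2, 22, THF, −78 °C; then 21, −78 °C; aq. NH4Cl
Reagents that add atoms: none
Why: Aldol addition of the lithium enolate 23 to the enal carbonyl (1,2-addition at low temperature); the two new centres are removed in the next step, so their configuration is of no account.

Step 15
Reactants: 24 (6E,8R)-8-{[(tert-butyldimethylsilyl)oxy]methyl}-5-hydroxy-4-methyldodec-6-en-3-one
Product: 26 (4E,6E,8R)-8-{[(tert-butyldimethylsilyl)oxy]methyl}-4-methyldodeca-4,6-dien-3-one, via mesylate 25 (not isolated)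
Conditions: MsCl, Et3N, CH2Cl2, 0 °C; then DBU, 0 °C to rt
Reagents that add atoms: none
Why: Mesylation followed by E1cB elimination through mesylate 25 should give the conjugated dienone, with the E geometry of the α-methyl enone favoured as the less strained isomer.

**Union and endgame**

Step 16
Reactants: 26 (4E,6E,8R)-8-{[(tert-butyldimethylsilyl)oxy]methyl}-4-methyldodeca-4,6-dien-3-one; 11 (2E,4E,6S,7R)-6-(tert-butyldimethylsilyloxy)-3,7-dimethyl-8-oxonona-2,4-dienal
Product: 28 (3R,4S,5E,7E,9R,10S,12E,14E,16R)-4-(tert-butyldimethylsilyloxy)-16-{[(tert-butyldimethylsilyl)oxy]methyl}-9-hydroxy-3,7,10,12-tetramethylicosa-5,7,12,14-tetraene-2,11-dione, via enol diisopinocampheylborinate 27 (not isolated)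
Conditions: (−)-Ipc2BOTf (1.2 equiv), iPr2NEt, 26 (1.3 equiv), CH2Cl2, −78 °C; then 11 (1.0 equiv), −78 to −20 °C; pH 7 buffer, MeOH, H2O2, 0 °C
Reagents that add atoms: none
Why: Reagent-controlled syn aldol reaction through the Z-enol borinate 27 and a chair transition state, in which the isopinocampheyl groups should send the enolate to the si face of the aldehyde and so set the 9R hydroxyl and 10S methyl centres, the ketone being kept in slight excess over the triflate so that no free borylating agent meets the methyl ketone of 11.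

Step 17
Reactants: 28 (3R,4S,5E,7E,9R,10S,12E,14E,16R)-4-(tert-butyldimethylsilyloxy)-16-{[(tert-butyldimethylsilyl)oxy]methyl}-9-hydroxy-3,7,10,12-tetramethylicosa-5,7,12,14-tetraene-2,11-dione; 29 benzaldehyde
Product: 30 (3R,4S,5E,7E,9R,10R,11S,12E,14E,16R)-4-(tert-butyldimethylsilyloxy)-16-{[(tert-butyldimethylsilyl)oxy]methyl}-11-hydroxy-3,7,10,12-tetramethyl-2-oxoicosa-5,7,12,14-tetraen-9-yl benzoate
Conditions: SmI2 (0.3 equiv), 29 (6 equiv), THF, −10 °C
Reagents that add atoms: none
Why: Evans–Tishchenko reduction, in which the samarium-bound hemiacetal of benzaldehyde delivers hydride intramolecularly to the β-hydroxy ketone only, so that the new 11S hydroxyl should be 1,3-anti and the benzoate should rest on the C9 oxygen alone.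

Step 18
Reactants: 30 (3R,4S,5E,7E,9R,10R,11S,12E,14E,16R)-4-(tert-butyldimethylsilyloxy)-16-{[(tert-butyldimethylsilyl)oxy]methyl}-11-hydroxy-3,7,10,12-tetramethyl-2-oxoicosa-5,7,12,14-tetraen-9-yl benzoate; 31 carbon monoxide
Product: 34 (3S,4S,5S)-3-[(1E,3E,5S,6R)-5-(tert-butyldimethylsilyloxy)-2,6-dimethyl-7-oxoocta-1,3-dienyl]-5-[(2E,4E,6R)-6-{[(tert-butyldimethylsilyl)oxy]methyl}deca-2,4-dien-2-yl]-4-methyldihydrofuran-2(3H)-one, via allylpalladium benzoate 32 (not isolated), via acylpalladium benzoate 33 (not isolated)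
Conditions: Pd2(dba)3 (5 mol %), PPh3 (20 mol %), iPr2NEt (1.5 equiv), CO (20 bar), THF, 45 °C
Reagents that add atoms: none
Why: Proposed new method: zerovalent palladium ionises the dienylic benzoate of 30 anti to the leaving group to give allylpalladium 32, carbon monoxide inserts into the Pd–C bond at the secondary terminus with retention to give acylpalladium 33, and the 1,3-placed free hydroxyl attacks the acyl carbon, releasing the catalyst and benzoic acid. The closest known reaction types are the palladium-catalysed decarboxylative carbonylation of 4-vinyl-1,3-dioxan-2-ones to α-vinyl-γ-butyrolactones and the alkoxycarbonylation of allylic esters, both with net inversion; a dienylic benzoate with a free 1,3-hydroxyl is the extension. The one ring, the γ-lactone, closes by 5-exo-trig attack of the C5 oxygen (lactone numbering) on the acylpalladium carbonyl C2. The new stereocentre C3 is fixed by the anti-ionisation and retentive-insertion sequence, so the benzoate carbon set in step 16 becomes the C3–C2 centre with inversion, which turns the 3,4-syn-3,5-anti chain into the all-trans lactone, also the thermodynamic isomer. The step needs ionisation at C3–O only, carbon monoxide capture at C3 and no scrambling: only the C3 oxygen carries an acyl group after step 17, an acylpalladium at the far diene terminus cannot be reached by any hydroxyl through a small ring and reverts, and carbon monoxide pressure keeps insertion ahead of β-hydride loss and O-allylation.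

Step 19
Reactants: 34 (3S,4S,5S)-3-[(1E,3E,5S,6R)-5-(tert-butyldimethylsilyloxy)-2,6-dimethyl-7-oxoocta-1,3-dienyl]-5-[(2E,4E,6R)-6-{[(tert-butyldimethylsilyl)oxy]methyl}deca-2,4-dien-2-yl]-4-methyldihydrofuran-2(3H)-one
Product: 35 (3S,4S,5S)-3-[(1E,3E,5S,6R)-5-hydroxy-2,6-dimethyl-7-oxoocta-1,3-dienyl]-5-[(2E,4E,6R)-6-(hydroxymethyl)deca-2,4-dien-2-yl]-4-methyldihydrofuran-2(3H)-one
Conditions: HF·pyridine, pyridine, THF, 0 °C to rt
Reagents that add atoms: none
Why: Fluoride cleavage of both silyl ethers with pyridine-buffered HF·pyridine should be mild enough to spare the β,γ-unsaturated lactone centre and the β-hydroxy ketone.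

**Compound list**

1 | prenyl acetate (3-methylbut-2-en-1-yl acetate) | CC(C)=CCOC(C)=O | starting material
2 | (2E)-4-acetoxy-2-methylbut-2-enal | CC(=O)OC/C=C(\C)C=O | intermediate
3 | (triphenylphosphoranylidene)acetaldehyde | O=CC=P(c1ccccc1)(c1ccccc1)c1ccccc1 | starting material
4 | (2E,4E)-6-acetoxy-4-methylhexa-2,4-dienal | CC(=O)OC/C=C(C)/C=C/C=O | intermediate
5 | (R)-4-benzyl-3-propionyloxazolidin-2-one | CCC(=O)N1[C@H](Cc2ccccc2)COC1=O | starting material
6 | di-n-butylboron (Z)-enolate of 5 (not isolated) | C/C=C(\OB(CCCC)CCCC)N1[C@H](Cc2ccccc2)COC1=O | intermediate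
7 | (R)-4-benzyl-3-[(2R,3S,4E,6E)-8-acetoxy-3-hydroxy-2,6-dimethylocta-4,6-dienoyl]oxazolidin-2-one | CC(=O)OC/C=C(C)/C=C/[C@H](O)[C@@H](C)C(=O)N1[C@H](Cc2ccccc2)COC1=O | intermediate
8 | (2R,3S,4E,6E)-8-acetoxy-3-hydroxy-N-methoxy-N,2,6-trimethylocta-4,6-dienamide | CC(=O)OC/C=C(C)/C=C/[C@H](O)[C@@H](C)C(=O)N(C)OC | intermediate
9 | (2R,3S,4E,6E)-8-acetoxy-3-(tert-butyldimethylsilyloxy)-N-methoxy-N,2,6-trimethylocta-4,6-dienamide | CC(=O)OC/C=C(C)/C=C/[C@H](O[Si](C)(C)C(C)(C)C)[C@@H](C)C(=O)N(C)OC | intermediate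
10 | (3R,4S,5E,7E)-4-(tert-butyldimethylsilyloxy)-9-hydroxy-3,7-dimethylnona-5,7-dien-2-one | OC/C=C(C)/C=C/[C@H](O[Si](C)(C)C(C)(C)C)[C@@H](C)C(C)=O | intermediate
11 | (2E,4E,6S,7R)-6-(tert-butyldimethylsilyloxy)-3,7-dimethyl-8-oxonona-2,4-dienal (west dienal) | O=C/C=C(C)/C=C/[C@H](O[Si](C)(C)C(C)(C)C)[C@@H](C)C(C)=O | intermediate
12 | hexanoyl chloride | CCCCCC(=O)Cl | starting material
13 | (R)-4-benzyloxazolidin-2-one | O=C1N[C@H](Cc2ccccc2)CO1 | starting material
14 | N-lithio-(R)-4-benzyloxazolidin-2-one (not isolated) | [Li]N1[C@H](Cc2ccccc2)COC1=O | intermediate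
15 | (R)-4-benzyl-3-hexanoyloxazolidin-2-one | CCCCCC(=O)N1[C@H](Cc2ccccc2)COC1=O | intermediate
16 | trichlorotitanium (Z)-enolate of 15 (not isolated) | CCCC/C=C(\O[Ti](Cl)(Cl)Cl)N1[C@H](Cc2ccccc2)COC1=O | intermediate
17 | (R)-4-benzyl-3-[(2S)-2-(hydroxymethyl)hexanoyl]oxazolidin-2-one | CCCC[C@@H](CO)C(=O)N1[C@H](Cc2ccccc2)COC1=O | intermediate
18 | (R)-4-benzyl-3-[(2S)-2-{[(tert-butyldimethylsilyl)oxy]methyl}hexanoyl]oxazolidin-2-one | CCCC[C@@H](CO[Si](C)(C)C(C)(C)C)C(=O)N1[C@H](Cc2ccccc2)COC1=O | intermediate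
19 | (2R)-2-{[(tert-butyldimethylsilyl)oxy]methyl}hexan-1-ol | CCCC[C@H](CO)CO[Si](C)(C)C(C)(C)C | intermediate
20 | (2S)-2-{[(tert-butyldimethylsilyl)oxy]methyl}hexanal | CCCC[C@H](C=O)CO[Si](C)(C)C(C)(C)C | intermediate
21 | (2E,4R)-4-{[(tert-butyldimethylsilyl)oxy]methyl}oct-2-enal (east enal) | CCCC[C@H](/C=C/C=O)CO[Si](C)(C)C(C)(C)C | intermediate
22 | pentan-3-one | CCC(=O)CC | starting material
23 | lithium enolate of pentan-3-one, mainly E (not isolated) | C/C=C(\CC)O[Li] | intermediate
24 | (6E,8R)-8-{[(tert-butyldimethylsilyl)oxy]methyl}-5-hydroxy-4-methyldodec-6-en-3-one, mixture of C4 and C5 epimers | CCCC[C@H](/C=C/C(O)C(C)C(=O)CC)CO[Si](C)(C)C(C)(C)C | intermediate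
25 | methanesulfonate of 24 (not isolated) | CCCC[C@H](/C=C/C(OS(C)(=O)=O)C(C)C(=O)CC)CO[Si](C)(C)C(C)(C)C | intermediate
26 | (4E,6E,8R)-8-{[(tert-butyldimethylsilyl)oxy]methyl}-4-methyldodeca-4,6-dien-3-one (east ethyl dienyl ketone) | CCCC[C@H](/C=C/C=C(\C)C(=O)CC)CO[Si](C)(C)C(C)(C)C | intermediate
27 | (Z)-enol diisopinocampheylborinate of 26, isopinocampheyl groups from (+)-α-pinene (not isolated) | C/C=C(\OB([C@@H]1C[C@@H]2C[C@H]([C@H]1C)C2(C)C)[C@@H]1C[C@@H]2C[C@H]([C@H]1C)C2(C)C)C(/C)=C/C=C/[C@@H](CCCC)CO[Si](C)(C)C(C)(C)C | intermediate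
28 | (3R,4S,5E,7E,9R,10S,12E,14E,16R)-4-(tert-butyldimethylsilyloxy)-16-{[(tert-butyldimethylsilyl)oxy]methyl}-9-hydroxy-3,7,10,12-tetramethylicosa-5,7,12,14-tetraene-2,11-dione (linear syn-aldol adduct) | CCCC[C@H](/C=C/C=C(\C)C(=O)[C@@H](C)[C@H](O)/C=C(C)/C=C/[C@H](O[Si](C)(C)C(C)(C)C)[C@@H](C)C(C)=O)CO[Si](C)(C)C(C)(C)C | intermediate
29 | benzaldehyde | O=Cc1ccccc1 | starting material
30 | (3R,4S,5E,7E,9R,10R,11S,12E,14E,16R)-4-(tert-butyldimethylsilyloxy)-16-{[(tert-butyldimethylsilyl)oxy]methyl}-11-hydroxy-3,7,10,12-tetramethyl-2-oxoicosa-5,7,12,14-tetraen-9-yl benzoate | CCCC[C@H](/C=C/C=C(\C)[C@@H](O)[C@@H](C)[C@H](OC(=O)c1ccccc1)/C=C(C)/C=C/[C@H](O[Si](C)(C)C(C)(C)C)[C@@H](C)C(C)=O)CO[Si](C)(C)C(C)(C)C | intermediate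
31 | carbon monoxide | [C-]#[O+] | starting material
32 | allylpalladium benzoate from 30, drawn as the σ-form at the former benzoate carbon, phosphine ligands omitted (not isolated) | CCCC[C@H](/C=C/C=C(\C)[C@@H](O)[C@@H](C)[C@@H]([Pd]OC(=O)c1ccccc1)/C=C(C)/C=C/[C@H](O[Si](C)(C)C(C)(C)C)[C@@H](C)C(C)=O)CO[Si](C)(C)C(C)(C)C | intermediate
33 | acylpalladium benzoate, phosphine ligands omitted (not isolated) | CCCC[C@H](/C=C/C=C(\C)[C@@H](O)[C@@H](C)[C@@H](C(=O)[Pd]OC(=O)c1ccccc1)/C=C(C)/C=C/[C@H](O[Si](C)(C)C(C)(C)C)[C@@H](C)C(C)=O)CO[Si](C)(C)C(C)(C)C | intermediate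
34 | (3S,4S,5S)-3-[(1E,3E,5S,6R)-5-(tert-butyldimethylsilyloxy)-2,6-dimethyl-7-oxoocta-1,3-dienyl]-5-[(2E,4E,6R)-6-{[(tert-butyldimethylsilyl)oxy]methyl}deca-2,4-dien-2-yl]-4-methyldihydrofuran-2(3H)-one (bis-silyl lactone) | CCCC[C@H](/C=C/C=C(\C)[C@H]1OC(=O)[C@@H](/C=C(C)/C=C/[C@H](O[Si](C)(C)C(C)(C)C)[C@@H](C)C(C)=O)[C@@H]1C)CO[Si](C)(C)C(C)(C)C | intermediate
35 | (3S,4S,5S)-3-[(1E,3E,5S,6R)-5-hydroxy-2,6-dimethyl-7-oxoocta-1,3-dienyl]-5-[(2E,4E,6R)-6-(hydroxymethyl)deca-2,4-dien-2-yl]-4-methyldihydrofuran-2(3H)-one (CNP0187795.2) | CCCC[C@H](/C=C/C=C(\C)[C@H]1OC(=O)[C@@H](/C=C(C)/C=C/[C@H](O)[C@@H](C)C(C)=O)[C@@H]1C)CO | target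

**Step count and risks**

Total step count: 19. Longest linear sequence: 12 steps (hexanoyl chloride to the target, steps 8 to 15 and 16 to 19); the west branch has 7 steps before the union.

Steps most likely to fail:

1. Step 18 (carbonylative lactonisation). Carbon monoxide insertion and hydroxyl capture may be outrun by β-hydride loss from the allyl complex or by O-allylation by the free hydroxyl, and the dienylic C–O bond of the finished lactone may be ionised again by the catalyst. The fallback separates carbonylation from ring closure and uses known chemistry. It sets out from 30: silylation of the free hydroxyl (TESOTf, 2,6-lutidine, CH2Cl2, −78 °C) should give the triethylsilyl ether F1. Intermolecular methoxycarbonylation of the dienylic benzoate (Pd(OAc)2, PPh3, iPr2NEt, MeOH/THF, CO 30 bar, 50 °C), the established alkoxycarbonylation of allylic esters with net inversion, should give the methyl ester F2. HF·pyridine in pyridine/THF then removes all three silyl groups and the freed γ-hydroxy ester lactonises (PPTS, CH2Cl2 if needed), so the fallback comes back to the route at 35. No hydroxyl competes for the allyl complex and no palladium-labile lactone is present during carbonylation. Without the tether, capture at the secondary allyl terminus rests on insertion being faster than migration of palladium through the methyl-bearing tertiary carbon.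

2. Step 16 (boron aldol union). Reagent control may give poor facial selectivity between two partners whose stereocentres are remote, and conversion may suffer if the borylating agent engages the methyl ketone of the aldehyde. The fallback replaces reagent control by auxiliary control and an acyl cross-coupling. From 11, an Evans syn aldol with (S)-4-benzyl-3-propionyloxazolidin-2-one (n-Bu2BOTf, iPr2NEt, CH2Cl2, −78 to 0 °C) should give the imide F3, and LiSEt (EtSH, n-BuLi, THF, 0 °C) should turn it into the S-ethyl thioester F4. From 21, Corey–Fuchs dibromo-olefination (CBr4, PPh3, CH2Cl2, 0 °C) should give the dibromodiene F5, n-BuLi then MeI (THF, −78 °C) the methyl enyne F6, and syn-hydroboration with catecholborane followed by hydrolysis the dienylboronic acid F7, boron going to the methyl-bearing carbon away from the alkene. Liebeskind–Srogl coupling of F4 with F7 (Pd2(dba)3, tri(2-furyl)phosphine, copper thiophene-2-carboxylate CuO2CC4H3S, THF, 50 °C), which tolerates the ketone and the free hydroxyl, comes back to the route at 28.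

3. Step 19 (global desilylation). Fluoride and pyridine may epimerise or conjugate the β,γ-unsaturated lactone centre, water may be lost from the freed β-hydroxy ketone, or the secondary silyl ether may leave too slowly. The fallback changes the order of events so that the lactone never meets fluoride. It sets out from 30: both silyl ethers are removed first (HF·pyridine, pyridine, THF, 0 °C to rt) to give the trihydroxy benzoate F8, the benzoate being stable to these conditions. The carbonylative lactonisation of step 18 is then run on F8 and delivers 35 directly; this relies on the same proposed cyclocarbonylation. Only the 1,3-hydroxyl can close a five-membered ring on the acylpalladium, the other two hydroxyls being too remote.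

**Further compounds**

F1 | step 18 | triethylsilyl ether of 30 at the C11 hydroxyl, (3R,4S,5E,7E,9R,10S,11S,12E,14E,16R)-4-(tert-butyldimethylsilyloxy)-16-{[(tert-butyldimethylsilyl)oxy]methyl}-3,7,10,12-tetramethyl-2-oxo-11-(triethylsilyloxy)icosa-5,7,12,14-tetraen-9-yl benzoate | CCCC[C@H](/C=C/C=C(\C)[C@@H](O[Si](CC)(CC)CC)[C@@H](C)[C@H](OC(=O)c1ccccc1)/C=C(C)/C=C/[C@H](O[Si](C)(C)C(C)(C)C)[C@@H](C)C(C)=O)CO[Si](C)(C)C(C)(C)C
F2 | step 18 | methyl ester from F1 with the benzoate carbon inverted and now bearing CO2Me | CCCC[C@H](/C=C/C=C(\C)[C@@H](O[Si](CC)(CC)CC)[C@@H](C)[C@@H](C(=O)OC)/C=C(C)/C=C/[C@H](O[Si](C)(C)C(C)(C)C)[C@@H](C)C(C)=O)CO[Si](C)(C)C(C)(C)C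
F3 | step 16 | (S)-4-benzyl-3-[(2S,3R,4E,6E,8S,9R)-8-(tert-butyldimethylsilyloxy)-3-hydroxy-2,5,9-trimethyl-10-oxoundeca-4,6-dienoyl]oxazolidin-2-one | O=C(N1[C@@H](Cc2ccccc2)COC1=O)[C@@H](C)[C@H](O)/C=C(C)/C=C/[C@H](O[Si](C)(C)C(C)(C)C)[C@@H](C)C(C)=O
F4 | step 16 | S-ethyl (2S,3R,4E,6E,8S,9R)-8-(tert-butyldimethylsilyloxy)-3-hydroxy-2,5,9-trimethyl-10-oxoundeca-4,6-dienethioate | CCSC(=O)[C@@H](C)[C@H](O)/C=C(C)/C=C/[C@H](O[Si](C)(C)C(C)(C)C)[C@@H](C)C(C)=O
F5 | step 16 | (R,E)-tert-butyl[(2-butyl-6,6-dibromohexa-3,5-dienyl)oxy]dimethylsilane | CCCC[C@H](/C=C/C=C(Br)Br)CO[Si](C)(C)C(C)(C)C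
F6 | step 16 | (R,E)-tert-butyl[(2-butylhept-3-en-5-ynyl)oxy]dimethylsilane | CCCC[C@H](/C=C/C#CC)CO[Si](C)(C)C(C)(C)C
F7 | step 16 | [(2Z,4E,6R)-6-{[(tert-butyldimethylsilyl)oxy]methyl}deca-2,4-dien-2-yl]boronic acid | CCCC[C@H](/C=C/C=C(\C)B(O)O)CO[Si](C)(C)C(C)(C)C
F8 | step 19 | (3R,4S,5E,7E,9R,10R,11S,12E,14E,16R)-4,11-dihydroxy-16-(hydroxymethyl)-3,7,10,12-tetramethyl-2-oxoicosa-5,7,12,14-tetraen-9-yl benzoate | CCCC[C@H](/C=C/C=C(\C)[C@@H](O)[C@@H](C)[C@H](OC(=O)c1ccccc1)/C=C(C)/C=C/[C@H](O)[C@@H](C)C(C)=O)CO
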